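# Proposal: synthesis of the all-cis furofuranone 17 by iodide-catalysed Cloke–Wilson ring expansion of a diaroylcyclopropane

## The problem

Target 17 is a cis-fused 3,7-dioxabicyclo[3.3.0]octan-2-one. A γ-lactone (ring A: C1–O2–C3(=O)–C4–C5) and a tetrahydrofuran (ring B: C4–C5–C6–O7–C8) share the C4–C5 bond; C1 carries the 4-hydroxy-3,5-dimethoxyphenyl (syringyl) group and C8 the 3,4-dihydroxyphenyl (catechol) group. The four contiguous stereocentres C1, C5, C4 and C8 have their hydrogens on one face, so both aryl groups stand on the concave face of the bicycle. This crowded arrangement has to be installed under kinetic control and never exposed to equilibrating conditions afterwards. C5 is the pivot: a catalyst-set C1 can be tied to C5 while C5 is still epimerisable, the cis fusion makes C4 follow C5, and a concave aryl group at C1 screens one face of ring B so that C4 and C8 can be set together from the open face. Both C1–O2 and C8–O7 are benzylic C–O bonds to electron-rich rings and become para-hydroxybenzylic once the phenols are free. Acid ionises them, base opens them through quinone methides, and hydrogenolysis can cleave them; the catechol is air-sensitive, so the phenols should be unmasked last and under neutral conditions. The enabling feature is ring B: O7 lies between the unsubstituted C6H2 and the aryl-bearing C8, and C8 is bonded to the carboxyl-bearing C4, so C3–C4–C8–O7 is a β-keto ester in enol ether form. O7–C6–C5–C4 is what forms when the ketone oxygen of an aroyl group on cyclopropane carbon C4 captures the ring methylene C6 of a C4–C5–C6 cyclopropane.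

## Retrosynthesis

**17 from 15 (through 16).** The C4–H and C8–H bonds and the three O–benzyl bonds are cut together. Syn addition of hydrogen to a C4=C8 double bond sets both centres in one event, and in ene-lactone 15 the syringyl group on C1 lies over ring B, so only the H5 face is open. That is exactly the all-cis array, which a late bond to C8 (aryl addition or ether closure under ionising conditions) would not deliver reliably. Benzyl ethers are chosen because they fall in the same neutral operation. The forward step must saturate a tetrasubstituted enol ether without cleaving the benzylic C–O bonds.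

**15 from 14.** The acyl bond C3–O2 of the lactone is cut. Closing through the acyl carbon leaves C1–O intact, so the carbinol configuration of 14 is carried over unchanged; closing through C1 (alkyl–oxygen) would invert and is held in reserve. The forward step is a base-catalysed transesterification, which avoids acid at the electron-rich benzylic carbinol.

**14 from 13.** The C1–H bond is cut, leading back to the aryl ketone 13. C5 in 13 is α to the ketone and allylic, hence configurationally labile. A catalyst-controlled transfer hydrogenation can therefore fix C1 and select one C5 epimer in the same step, converting racemic 13 into one stereoisomer. Setting C5 earlier by an asymmetric ring construction would be pointless for the same lability. The forward step must give the (S)-carbinol and the C5 epimer in which C1–O and C6 are syn.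

**13 from 11 (through 12).** This is the key disconnection: the O7–C6 bond is cut and a C4–C6 bond is restored, which gives the 1,2-diaroylcyclopropane ester 11. A direct union of a β-keto ester with an aryl vinyl ketone by Michael addition and O-alkylation would bond C4 to C6 and O7 to C5, the wrong way round. The cyclopropane detour makes C4–C6 and C4–C5 first and then trades C4–C6 for O7–C6, which leaves the required C4–C5 bond and places the aroyl group on C5. Dihydrofuran 13 contains every skeletal atom of 17, with both aryl groups in place. The forward step needs nucleophilic ring opening at C6 and ring closure through the ketone oxygen.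

**11 from 5 and 9 (through 10).** The bonds C4–C6 and C4–C5 are cut, leading back to the bromo β-keto ester 5 and the aryl vinyl ketone 9. Placing the halogen on the dicarbonyl carbon makes the ring closure a 3-exo-tet C-alkylation by a simple ketone enolate. This is cleaner than the reverse polarity (halogen on the enone), where O-alkylation of the dicarbonyl enolate competes. The relative configuration of 11 does not matter.

**5 from 4, 4 from 2 and 3, 2 from 1; 9 from 7 (through 8), 7 from 6.** The C4–Br bond, the C3–C4 bond and the benzyl ethers are cut on one side; the C5–C6 bond (a one-carbon Mannich methylenation) and one benzyl ether on the other. Both halves start from commercial acetophenones 1 and 6, and 3 supplies the lactone carbonyl carbon. All these steps are standard enolate chemistry.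

## Roads not taken

**Alternative 1:** Cascade through O7–C8, C4–C5 and O2–C3. Epoxy alcohol A2 and benzylidene malonate A3 would be combined with catalytic alkoxide base. The alkoxide of A2 adds reversibly to A3 (O7–C8), the malonate anion opens the epoxide at C5 with inversion (C4–C5, ring B), and the released C1 alkoxide lactonises (ring A) to give A1. The extra ester on C4 is removed afterwards.
- Merits: highly convergent; absolute configuration comes from a catalytic asymmetric epoxidation; the C1/C5 relationship is stereospecific, because the trans epoxide with retention at C1 and inversion at C5 gives exactly the cis lactone. In this respect it is better than the chosen plan, which depends on the sense of a dynamic resolution.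
- Weak points: A3 is an electron-rich, poorly electrophilic acceptor and its oxa-Michael adducts revert easily. C8 is therefore set under equilibrium, with nothing to hold the catechol on the concave face. The electron-rich aryl epoxide can also open at benzylic C1 or undergo Payne rearrangement. Removing the C4 ester passes through a lactone enol β to O7, which invites retro-oxa-Michael opening and again loosens C8.
- Comparison: the chosen plan sets C8 and C4 together by syn addition to the only open face, which is a kinetic guarantee of the all-cis array. It pays for this with an uncertain C1/C5 sense, for which a fallback with inversion at C1 exists.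

**Alternative 2:** Cut through C1–C5 and C3–C4 ([2+2]), then oxygen insertion. Acid chloride A5 is dehydrochlorinated by a tertiary amine to arylketene A6, which adds across A7 to give the endo cyclobutanone A4. Peracid oxygen insertion on the benzylic side then gives lactone A8.
- Merits: the shortest entry to the fused core; cis fusion is automatic; ketene cycloaddition places the aryl group endo, matching the concave syringyl group; the oxygen insertion proceeds with retention.
- Weak points: an unactivated cis-alkene such as A7 is a poor partner for a monoarylketene, which dimerises; the product is racemic, and there is no established asymmetric version. C8 is still a methylene group in A8. The catechol would have to be introduced by functionalising a C–H bond next to O7, choosing C8 over C6 and the concave face over the convex one.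
- Comparison: the chosen plan brings both aryl groups in from the start as acetophenones and needs no late C–H chemistry; it is longer to the bicycle but complete when it arrives.

**Alternative 3:** Cut through O7–C8 and C8–H. Keto lactone A10, treated with a strong acid and a trialkylsilane, closes to the cyclic hemiketal and the oxocarbenium ion. Hydride then adds to C8 from the convex face while C4 settles into the cis fusion, giving A9, the tribenzyl ether of 17.
- Merits: the stereochemical logic at C8 is the same as in the chosen plan. It avoids hydrogenating a tetrasubstituted alkene and so carries no risk of metal-mediated C–O hydrogenolysis before deprotection; in this respect it is better.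
- Weak points: strong acid meets two electron-rich benzylic C–O bonds. Ionisation at C1 would move the syringyl group to the convex face or lead to ionic hydrogenolysis, and the product aryl ether can be over-reduced. The route to A10 with the cis C1/C5 relationship is also left open and needs its own asymmetric solution plus an α-aroylation.
- Comparison: A10 is the ring-opened hydrate of 15, so the chosen plan reaches the same oxidation pattern in three C–C bond-forming operations and saturates it under neutral conditions. It must accept a forcing hydrogenation in exchange.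

Key step: step 7

## Route

Assumption: the target is taken exactly as drawn, (3S,3aS,6S,6aR), with the hydrogens at C1, C5, C4 and C8 on one face; 11 and 13 are racemic and 11 is carried on as whatever diastereomer mixture forms.

Step 1
Reactants: 1 3,4-dihydroxyacetophenone
Product: 2 1-[3,4-bis(benzyloxy)phenyl]ethan-1-one
Conditions: BnBr (2.2 equiv), K2CO3, DMF, 60 °C
Reagents that add atoms: benzyl bromide, BrCc1ccccc1
Why: Williamson etherification of both phenoxides with a benzylic halide (SN2); the aryl ketone is inert to carbonate base.

Step 2
Reactants: 2 1-[3,4-bis(benzyloxy)phenyl]ethan-1-one; 3 dimethyl carbonate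
Product: 4 methyl 3-[3,4-bis(benzyloxy)phenyl]-3-oxopropanoate
Conditions: NaH (2.5 equiv), THF, reflux; then aq. HCl
Reagents that add atoms: none
Why: Crossed Claisen condensation (C-methoxycarbonylation) of the methyl ketone enolate with the carbonate; the product is removed as its stabilised sodium enolate, which drives the reaction and prevents a second acylation.

Step 3
Reactants: 4 methyl 3-[3,4-bis(benzyloxy)phenyl]-3-oxopropanoate
Product: 5 methyl 3-[3,4-bis(benzyloxy)phenyl]-2-bromo-3-oxopropanoate (racemic)
Conditions: NBS (1.0 equiv), NH4OAc (10 mol %), CH2Cl2/Et2O, 0 °C to rt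
Reagents that add atoms: N-bromosuccinimide, O=C1CCC(=O)N1Br
Why: Electrophilic α-bromination of the enolised β-keto ester; one equivalent at low temperature stops at the monobromide, and the acyl-deactivated arene is not brominated.

Step 4
Reactants: 6 acetosyringone (1-(4-hydroxy-3,5-dimethoxyphenyl)ethan-1-one)
Product: 7 1-[4-(benzyloxy)-3,5-dimethoxyphenyl]ethan-1-one
Conditions: BnBr (1.2 equiv), K2CO3, DMF, 60 °C
Reagents that add atoms: benzyl bromide, BrCc1ccccc1
Why: Williamson etherification; the phenol flanked by two methoxy groups is hindered but is alkylated cleanly by the unhindered benzylic bromide in warm DMF.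

Step 5
Reactants: 7 1-[4-(benzyloxy)-3,5-dimethoxyphenyl]ethan-1-one
Product: 9 1-[4-(benzyloxy)-3,5-dimethoxyphenyl]prop-2-en-1-one, via Mannich base 8 (not isolated)
Conditions: (CH2O)n (3 equiv), PhNHMe·CF3CO2H (1.5 equiv), THF, reflux; used at once
Reagents that add atoms: paraformaldehyde (formaldehyde source), C=O
Why: Mannich condensation of the methyl ketone with the iminium ion formed from formaldehyde and the anilinium salt, followed by in situ β-elimination of the weakly basic amine from 8. The methyl group is the only enolisable position, so a single methylene is introduced.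

Step 6
Reactants: 5 methyl 3-[3,4-bis(benzyloxy)phenyl]-2-bromo-3-oxopropanoate; 9 1-[4-(benzyloxy)-3,5-dimethoxyphenyl]prop-2-en-1-one
Product: 11 methyl 1-[3,4-bis(benzyloxy)benzoyl]-2-[4-(benzyloxy)-3,5-dimethoxybenzoyl]cyclopropane-1-carboxylate (racemic diastereomer mixture), via Michael adduct 10 (not isolated)
Conditions: K2CO3 (2 equiv), DMF, 0 °C to rt
Reagents that add atoms: none
Why: Michael-initiated ring closure: the soft enolate of 5 adds to the unhindered enone terminus (C4–C6), and the ketone enolate of 10 displaces the tertiary bromide in a 3-exo-tet closure (C4–C5). Both relative configurations of 11 converge later because C4 becomes trigonal in step 7.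

Step 7
Reactants: 11 methyl 1-[3,4-bis(benzyloxy)benzoyl]-2-[4-(benzyloxy)-3,5-dimethoxybenzoyl]cyclopropane-1-carboxylate
Product: 13 methyl 2-[3,4-bis(benzyloxy)phenyl]-4-[4-(benzyloxy)-3,5-dimethoxybenzoyl]-4,5-dihydrofuran-3-carboxylate (racemic), via iodo enolate 12 (not isolated)
Conditions: NaI (20 mol %), DMF, 80 °C, Ar
Reagents that add atoms: none
Why: Iodide-catalysed Cloke–Wilson rearrangement; the closest known type is the halide-promoted ring expansion of 1-acylcyclopropane-1-carboxylates and 1,1-diacylcyclopropanes to 4,5-dihydrofurans. The sequence begins with SN2 attack of iodide on C6, the only unsubstituted ring carbon; the C4–C6 bond breaks heterolytically and leaves the β-keto ester enolate 12. Ring B then closes by 5-exo-tet O-alkylation, in which the enolate oxygen of the catechol ketone (O7) displaces iodide at C6 and returns the catalyst. No stereocentre is created: C4 becomes trigonal, so the diastereomer composition of 11 is irrelevant, and C5 is not touched. Three selectivities are needed. Attack at C6 rather than at the aroyl-bearing C5 should follow from primary against secondary carbon and from the adjacent carbonyl disfavouring the loose, charge-separated transition state at C5, as with terminal glycidic esters and ketones, which soft nucleophiles open at the CH2 group. Cleavage of C4–C6 rather than C5–C6 follows from the leaving group, a β-keto ester enolate against a simple ketone enolate. O- over C-alkylation of 12 is secured thermodynamically, since C-alkylation only regenerates the strained ring while closure through the ketone oxygen gives the aryl-conjugated vinylogous carbonate irreversibly.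

Step 8
Reactants: 13 methyl 2-[3,4-bis(benzyloxy)phenyl]-4-[4-(benzyloxy)-3,5-dimethoxybenzoyl]-4,5-dihydrofuran-3-carboxylate (racemic)
Product: 14 methyl (4S)-2-[3,4-bis(benzyloxy)phenyl]-4-[(S)-[4-(benzyloxy)-3,5-dimethoxyphenyl](hydroxy)methyl]-4,5-dihydrofuran-3-carboxylate
Conditions: RuCl[(S,S)-TsDPEN](p-cymene) (2 mol %), HCO2H/Et3N (1:2), DMF, 40 °C
Reagents that add atoms: none
Why: Noyori–Ikariya asymmetric transfer hydrogenation under dynamic kinetic resolution: the (S,S)-catalyst should deliver hydride to the ketone face that gives the (S)-carbinol, as with simple aryl alkyl ketones, while C5 (α to the ketone and allylic) epimerises in the amine-rich medium. The faster-reacting C5 epimer should place H5 beside the syringyl ring, the ester-bearing sp2 carbon C4 beside the carbonyl oxygen and C6 anti to the incoming hydride, which keeps C4 clear of the aryl group and gives the (4S) ring centre with C1–O and C6 syn. This parallels the syn selectivity of the same reaction with 2-substituted 3-aryl-3-oxo carboxylic acid derivatives.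

Step 9
Reactants: 14 methyl (4S)-2-[3,4-bis(benzyloxy)phenyl]-4-[(S)-[4-(benzyloxy)-3,5-dimethoxyphenyl](hydroxy)methyl]-4,5-dihydrofuran-3-carboxylate
Product: 15 (3S,3aS)-6-[3,4-bis(benzyloxy)phenyl]-3-[4-(benzyloxy)-3,5-dimethoxyphenyl]-3a,4-dihydro-1H,3H-furo[3,4-c]furan-1-one
Conditions: 1,5,7-triazabicyclo[4.4.0]dec-5-ene (TBD, 10 mol %), 4 Å MS, toluene, 60 °C
Reagents that add atoms: none
Why: Base-catalysed intramolecular transesterification (5-exo-trig lactonisation) of the γ-hydroxy ester closes ring A. The C1–O bond is not broken, so C1 is retained, and acid is avoided so that the electron-rich benzylic carbinol cannot ionise.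

Step 10
Reactants: 15 (3S,3aS)-6-[3,4-bis(benzyloxy)phenyl]-3-[4-(benzyloxy)-3,5-dimethoxyphenyl]-3a,4-dihydro-1H,3H-furo[3,4-c]furan-1-one
Product: 17 (3S,3aS,6S,6aR)-6-(3,4-dihydroxyphenyl)-3-(4-hydroxy-3,5-dimethoxyphenyl)tetrahydro-1H,3H-furo[3,4-c]furan-1-one, via triphenol ene-lactone 16 (not isolated)
Conditions: H2 (4 bar), 10% Pd/C, EtOAc/THF, rt
Reagents that add atoms: none
Why: Heterogeneous hydrogenation: the three aryl benzyl ethers are hydrogenolysed first (16), then H2 adds syn to the tetrasubstituted enol ether C4=C8. The concave syringyl group and C1 cover one face of ring B, so both hydrogens should arrive on the H5 face, which gives the cis fusion at C4 and puts the catechol on the concave face at C8. The neutral medium keeps the benzylic C–O bonds from ionising.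

## Compound list

1 | 3,4-dihydroxyacetophenone | CC(=O)c1ccc(O)c(O)c1 | starting material
2 | 1-[3,4-bis(benzyloxy)phenyl]ethan-1-one | CC(=O)c1ccc(OCc2ccccc2)c(OCc2ccccc2)c1 | intermediate
3 | dimethyl carbonate | COC(=O)OC | starting material
4 | methyl 3-[3,4-bis(benzyloxy)phenyl]-3-oxopropanoate | COC(=O)CC(=O)c1ccc(OCc2ccccc2)c(OCc2ccccc2)c1 | intermediate
5 | methyl 3-[3,4-bis(benzyloxy)phenyl]-2-bromo-3-oxopropanoate (racemic) | COC(=O)C(Br)C(=O)c1ccc(OCc2ccccc2)c(OCc2ccccc2)c1 | intermediate
6 | acetosyringone | CC(=O)c1cc(OC)c(O)c(OC)c1 | starting material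
7 | 1-[4-(benzyloxy)-3,5-dimethoxyphenyl]ethan-1-one | CC(=O)c1cc(OC)c(OCc2ccccc2)c(OC)c1 | intermediate
8 | 1-[4-(benzyloxy)-3,5-dimethoxyphenyl]-3-[methyl(phenyl)amino]propan-1-one (Mannich base) | CN(CCC(=O)c1cc(OC)c(OCc2ccccc2)c(OC)c1)c1ccccc1 | intermediate (not isolated)
9 | 1-[4-(benzyloxy)-3,5-dimethoxyphenyl]prop-2-en-1-one | C=CC(=O)c1cc(OC)c(OCc2ccccc2)c(OC)c1 | intermediate
10 | methyl 2-[3,4-bis(benzyloxy)benzoyl]-5-[4-(benzyloxy)-3,5-dimethoxyphenyl]-2-bromo-5-oxopentanoate (racemic Michael adduct) | COC(=O)C(Br)(CCC(=O)c1cc(OC)c(OCc2ccccc2)c(OC)c1)C(=O)c1ccc(OCc2ccccc2)c(OCc2ccccc2)c1 | intermediate (not isolated)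
11 | methyl 1-[3,4-bis(benzyloxy)benzoyl]-2-[4-(benzyloxy)-3,5-dimethoxybenzoyl]cyclopropane-1-carboxylate (racemic, either relative configuration) | COC(=O)C1(CC1C(=O)c1cc(OC)c(OCc2ccccc2)c(OC)c1)C(=O)c1ccc(OCc2ccccc2)c(OCc2ccccc2)c1 | intermediate
12 | sodium enolate of methyl 2-[3,4-bis(benzyloxy)benzoyl]-3-[4-(benzyloxy)-3,5-dimethoxybenzoyl]-4-iodobutanoate (racemic) | COC(=O)C(C(CI)C(=O)c1cc(OC)c(OCc2ccccc2)c(OC)c1)=C([O-])c1ccc(OCc2ccccc2)c(OCc2ccccc2)c1.[Na+] | intermediate (not isolated)
13 | methyl 2-[3,4-bis(benzyloxy)phenyl]-4-[4-(benzyloxy)-3,5-dimethoxybenzoyl]-4,5-dihydrofuran-3-carboxylate (racemic) | COC(=O)C1=C(c2ccc(OCc3ccccc3)c(OCc3ccccc3)c2)OCC1C(=O)c1cc(OC)c(OCc2ccccc2)c(OC)c1 | intermediate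
14 | methyl (4S)-2-[3,4-bis(benzyloxy)phenyl]-4-[(S)-[4-(benzyloxy)-3,5-dimethoxyphenyl](hydroxy)methyl]-4,5-dihydrofuran-3-carboxylate | COc1cc([C@@H](O)[C@@H]2COC(c3ccc(OCc4ccccc4)c(OCc4ccccc4)c3)=C2C(=O)OC)cc(OC)c1OCc1ccccc1 | intermediate
15 | (3S,3aS)-6-[3,4-bis(benzyloxy)phenyl]-3-[4-(benzyloxy)-3,5-dimethoxyphenyl]-3a,4-dihydro-1H,3H-furo[3,4-c]furan-1-one | COc1cc([C@H]2OC(=O)C3=C(c4ccc(OCc5ccccc5)c(OCc5ccccc5)c4)OC[C@@H]23)cc(OC)c1OCc1ccccc1 | intermediate
16 | (3S,3aS)-6-(3,4-dihydroxyphenyl)-3-(4-hydroxy-3,5-dimethoxyphenyl)-3a,4-dihydro-1H,3H-furo[3,4-c]furan-1-one | COc1cc([C@H]2OC(=O)C3=C(c4ccc(O)c(O)c4)OC[C@@H]23)cc(OC)c1O | intermediate (not isolated)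
17 | (3S,3aS,6S,6aR)-6-(3,4-dihydroxyphenyl)-3-(4-hydroxy-3,5-dimethoxyphenyl)tetrahydro-1H,3H-furo[3,4-c]furan-1-one | COc1cc([C@H]2OC(=O)[C@@H]3[C@H]2CO[C@@H]3c2ccc(O)c(O)c2)cc(OC)c1O | target

## Step count and least certain steps

Total: 10 steps. Longest linear sequence: 8 steps (steps 1, 2, 3, 6, 7, 8, 9, 10, from 1).

**Step 7 (key step).** The most likely failure is loss of regiocontrol in the ring opening. Iodide may attack the aroyl-bearing C5, because C4–C5 is the bond weakened by all three acyl groups and displacement next to a carbonyl can be fast; O7 would then close onto C5. At the temperature needed for turnover, ester demethylation by iodide and air oxidation towards the furan are secondary risks. Fallback: set out from 5 and run the ring closure of step 6 with N-methoxy-N-methylacrylamide in place of 9, which should give the cyclopropane Weinreb amide F1. A carboxamide activates its α-carbon towards displacement far less than an aroyl group, so the NaI rearrangement should then open at C6 and give the dihydrofuran Weinreb amide F2. The syringyl ketone is installed afterwards by Weinreb ketone synthesis: commercial 4-bromo-2,6-dimethoxyphenol is benzylated to the aryl bromide F3, bromine–lithium exchange with n-BuLi at −78 °C gives the aryllithium F4, and its addition to F2 returns to the route at 13.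

**Step 8.** The most likely failure is the wrong sense of diastereoselection in the dynamic resolution. If the sp2 carbon C4 rather than C6 takes the position anti to hydride (the classical Felkin–Anh arrangement with C4 as the large group), the anti C1–O/C6 relationship results and, after closure, the syringyl group would sit on the convex face. Slow epimerisation of C5 or migration of the double bond in the basic medium are lesser risks. Fallback: set out from 13 with the enantiomeric catalyst RuCl[(R,R)-TsDPEN](p-cymene), which in that case should give the anti hydroxy ester F5 with the required (S) ring centre and an (R) carbinol. Mitsunobu reaction with 4-nitrobenzoic acid (PPh3, diisopropyl azodicarboxylate) inverts C1 to the 4-nitrobenzoate F6; the two meta methoxy groups and the twisted para benzyloxy group temper ionisation. K2CO3 in methanol then removes the acyl group and the liberated alkoxide lactonises, which returns to the route at 15.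

**Step 10.** The most likely failure is over-reduction. Hydrogenolysis of the C1–O2 or C8–O7 bond, which become para-hydroxybenzylic once the benzyl groups are gone, may compete with the slow saturation of the tetrasubstituted enol ether; double-bond migration on the metal could also scramble C5. Fallback: set out from 15 and hydrogenate the alkene alone with the homogeneous catalyst [Ir(cod)(PCy3)(py)]PF6 (H2, CH2Cl2), which reduces tetrasubstituted alkenes from the open face and leaves benzyl ethers and benzylic C–O bonds intact; this gives the tribenzyl ether F7. Brief transfer hydrogenolysis (10% Pd/C, cyclohexa-1,4-diene, EtOAc) then removes the benzyl groups and arrives at 17.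

**Step 5.** The most likely failure is loss of material by polymerisation or amine re-addition while the aryl vinyl ketone is isolated. Fallback: set out from 7 and carry out a classical Mannich reaction (dimethylamine hydrochloride, paraformaldehyde, catalytic HCl, ethanol, reflux) to the crystalline Mannich base hydrochloride F8. Neutralisation and quaternisation with MeI give the trimethylammonium iodide F9, a storable salt. Under the K2CO3/DMF conditions of step 6, F9 releases 9 by elimination only in the presence of the enolate of 5, so the enone is never isolated and the route is rejoined at 11.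

## Further compounds

F1 | step 7 | methyl 1-[3,4-bis(benzyloxy)benzoyl]-2-[methoxy(methyl)carbamoyl]cyclopropane-1-carboxylate (racemic) | COC(=O)C1(CC1C(=O)N(C)OC)C(=O)c1ccc(OCc2ccccc2)c(OCc2ccccc2)c1
F2 | step 7 | methyl 2-[3,4-bis(benzyloxy)phenyl]-4-[methoxy(methyl)carbamoyl]-4,5-dihydrofuran-3-carboxylate (racemic) | COC(=O)C1=C(c2ccc(OCc3ccccc3)c(OCc3ccccc3)c2)OCC1C(=O)N(C)OC
F3 | step 7 | 2-(benzyloxy)-5-bromo-1,3-dimethoxybenzene | COc1cc(Br)cc(OC)c1OCc1ccccc1
F4 | step 7 | [4-(benzyloxy)-3,5-dimethoxyphenyl]lithium | [Li]c1cc(OC)c(OCc2ccccc2)c(OC)c1
F5 | step 8 | methyl (4S)-2-[3,4-bis(benzyloxy)phenyl]-4-[(R)-[4-(benzyloxy)-3,5-dimethoxyphenyl](hydroxy)methyl]-4,5-dihydrofuran-3-carboxylate | COc1cc([C@H](O)[C@@H]2COC(c3ccc(OCc4ccccc4)c(OCc4ccccc4)c3)=C2C(=O)OC)cc(OC)c1OCc1ccccc1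
F6 | step 8 | methyl (4S)-2-[3,4-bis(benzyloxy)phenyl]-4-[(S)-[4-(benzyloxy)-3,5-dimethoxyphenyl](4-nitrobenzoyloxy)methyl]-4,5-dihydrofuran-3-carboxylate | COc1cc([C@@H](OC(=O)c3ccc(cc3)[N+](=O)[O-])[C@@H]2COC(c3ccc(OCc4ccccc4)c(OCc4ccccc4)c3)=C2C(=O)OC)cc(OC)c1OCc1ccccc1
F7 | step 10 | (3S,3aS,6S,6aR)-6-[3,4-bis(benzyloxy)phenyl]-3-[4-(benzyloxy)-3,5-dimethoxyphenyl]tetrahydro-1H,3H-furo[3,4-c]furan-1-one | COc1cc([C@H]2OC(=O)[C@@H]3[C@H]2CO[C@@H]3c2ccc(OCc4ccccc4)c(OCc4ccccc4)c2)cc(OC)c1OCc1ccccc1
F8 | step 5 | 1-[4-(benzyloxy)-3,5-dimethoxyphenyl]-3-(dimethylamino)propan-1-one hydrochloride | CN(C)CCC(=O)c1cc(OC)c(OCc2ccccc2)c(OC)c1.Cl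
F9 | step 5 | 3-[4-(benzyloxy)-3,5-dimethoxyphenyl]-N,N,N-trimethyl-3-oxopropan-1-aminium iodide | C[N+](C)(C)CCC(=O)c1cc(OC)c(OCc2ccccc2)c(OC)c1.[I-]
A1 | alternative 1 | benzyl 6-[3,4-bis(benzyloxy)phenyl]-3-[4-(benzyloxy)-3,5-dimethoxyphenyl]-1-oxotetrahydro-1H,3H-furo[3,4-c]furan-6a-carboxylate (configuration as in the SMILES) | COc1cc([C@H]2OC(=O)[C@]3(C(=O)OCc4ccccc4)[C@H]2CO[C@@H]3c2ccc(OCc4ccccc4)c(OCc4ccccc4)c2)cc(OC)c1OCc1ccccc1
A2 | alternative 1 | [(2R,3R)-3-[4-(benzyloxy)-3,5-dimethoxyphenyl]oxiran-2-yl]methanol | OC[C@H]1O[C@@H]1c1cc(OC)c(OCc2ccccc2)c(OC)c1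
A3 | alternative 1 | dibenzyl 2-[[3,4-bis(benzyloxy)phenyl]methylidene]propanedioate | O=C(OCc1ccccc1)C(=Cc1ccc(OCc2ccccc2)c(OCc2ccccc2)c1)C(=O)OCc1ccccc1
A4 | alternative 2 | endo-7-[4-(benzyloxy)-3,5-dimethoxyphenyl]-3-oxabicyclo[3.2.0]heptan-6-one (enantiomer that maps onto 17) | COc1cc([C@H]2C(=O)[C@@H]3[C@H]2COC3)cc(OC)c1OCc1ccccc1
A5 | alternative 2 | 2-[4-(benzyloxy)-3,5-dimethoxyphenyl]acetyl chloride | COc1cc(CC(=O)Cl)cc(OC)c1OCc1ccccc1
A6 | alternative 2 | 2-[4-(benzyloxy)-3,5-dimethoxyphenyl]ethen-1-one (arylketene) | COc1cc(C=C=O)cc(OC)c1OCc1ccccc1
A7 | alternative 2 | 2,5-dihydrofuran | C1OCC=C1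
A8 | alternative 2 | 3-[4-(benzyloxy)-3,5-dimethoxyphenyl]tetrahydro-1H,3H-furo[3,4-c]furan-1-one, unsubstituted at C8 (configuration as in the SMILES) | COc1cc([C@H]2OC(=O)[C@@H]3[C@H]2COC3)cc(OC)c1OCc1ccccc1
A9 | alternative 3 | (3S,3aS,6S,6aR)-6-[3,4-bis(benzyloxy)phenyl]-3-[4-(benzyloxy)-3,5-dimethoxyphenyl]tetrahydro-1H,3H-furo[3,4-c]furan-1-one | COc1cc([C@H]2OC(=O)[C@@H]3[C@H]2CO[C@@H]3c2ccc(OCc4ccccc4)c(OCc4ccccc4)c2)cc(OC)c1OCc1ccccc1
A10 | alternative 3 | 3-[3,4-bis(benzyloxy)benzoyl]-5-[4-(benzyloxy)-3,5-dimethoxyphenyl]-4-(hydroxymethyl)oxolan-2-one (C4 and C5 of the oxolanone cis as in the SMILES, C3 epimerisable) | COc1cc([C@H]2OC(=O)C(C(=O)c3ccc(OCc4ccccc4)c(OCc4ccccc4)c3)[C@H]2CO)cc(OC)c1OCc1ccccc1
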